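The isoflavone is cut at C3–C1' and O1–C2, so that ring C is built and ring B attached in a single anodic operation. The step exploits that both carbons of the C3–C1' bond are innately nucleophilic C–H positions: C3 is the α-carbon of a ring A enaminone next to the C4 carbonyl, and C1' lies para to the C4' oxygen of ring B. The precursor is an o-hydroxyaryl dimethylaminopropenone carrying O7 as a TIPS ether. Its partner, 2-bromophenol, brings the C3' bromine, which later takes the (Z)-alkenyl side chain, made from (R)-citronellal with all ten carbons kept.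

Key step: step 3

Remark on the side chain: Ar–CH=CH–CH(CH3)–CH2CH2CH=C(CH3)2 has exactly the ten carbons of citronellal, the aldehyde carbon becoming the carbon bonded to ring B. The alkyne needed is therefore (R)-3,7-dimethyloct-6-en-1-yne, formed by formal dehydration of the CH2–CHO unit, not the eleven-carbon alkyne of a one-carbon homologation. The priority order at C3 (C1–C2 arm > homoprenyl arm > methyl) never changes, so the R descriptor of citronellal is that of the target.

Remark on protection: O7 is carried as a TIPS ether, because an aryl silyl ether para to a carbonyl is prone to solvolysis and must survive hot amide acetal, HFIP and aqueous phosphate.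

Step 1
Reactants: 1 2,4-dihydroxyacetophenone
Product: 2 1-[2-hydroxy-4-(triisopropylsilyloxy)phenyl]ethan-1-one
Conditions: TIPSCl (1.05 equiv), imidazole (2.2 equiv), DMF, 0 °C to rt
Reagents that add atoms: triisopropylsilyl chloride, CC(C)[Si](Cl)(C(C)C)C(C)C
Why: Imidazole-mediated silyl ether formation; the 2-hydroxyl is held in a hydrogen bond to the ketone carbonyl and is much less nucleophilic, so one equivalent of silyl chloride should react only at the 4-hydroxyl.

Step 2
Reactants: 2 1-[2-hydroxy-4-(triisopropylsilyloxy)phenyl]ethan-1-one; 3 N,N-dimethylformamide dimethyl acetal (1.5 equiv)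
Product: 4 (E)-3-(dimethylamino)-1-[2-hydroxy-4-(triisopropylsilyloxy)phenyl]prop-2-en-1-one
Conditions: toluene, 90 °C
Reagents that add atoms: none
Why: Condensation of the methyl ketone with the amide acetal (enaminone formation with loss of two methanol) is the standard entry to o-hydroxyaryl enaminones and gives the E isomer, the chelated 2-hydroxyl staying free at this temperature.

Step 3
Reactants: 4 (E)-3-(dimethylamino)-1-[2-hydroxy-4-(triisopropylsilyloxy)phenyl]prop-2-en-1-one; 5 2-bromophenol (3 equiv)
Product: 8 3-(3-bromo-4-hydroxyphenyl)-7-(triisopropylsilyloxy)-4H-chromen-4-one, via C-arylated enaminone 6 (not isolated), via 2-(dimethylamino)chromanone 7 (not isolated)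
Conditions: undivided cell, boron-doped diamond (BDD) anode and cathode, constant current 5 mA/cm2, 2.2 F/mol based on 4, MeBu3N O3SOMe (0.1 M), 1,1,1,3,3,3-hexafluoropropan-2-ol (HFIP), slow addition of 4, rt; then 40 °C
Reagents that add atoms: none
Why: Proposed new method: anodic oxidation in HFIP should turn phenol 5 into its phenoxyl radical (directly, or by electron and proton transfer to the first-formed radical cation of 4), the π-nucleophilic α-carbon of enaminone 4 should add to the para carbon of that radical, and loss of a second electron and of two protons should give C-arylated enaminone 6 with ring B rearomatised while hydrogen forms at the cathode. The closest known reaction types are the oxidative C3–H functionalisation with annulation of o-hydroxyaryl enaminones to 3-substituted chromones, so far with heteroatom radicals or electrophiles, and the anodic dehydrogenative phenol–arene cross-coupling in fluorinated alcohols; a phenol has not been used as the carbon partner of an enaminone. Ring C then closes by 6-exo-trig addition of the ring A phenol oxygen to the iminium carbon C2 (the C3-protonated form of 6) to give aminal 7, and β-elimination of dimethylamine aromatises the pyranone. No stereocentre is formed. The step needs para over ortho selectivity on 5, which the higher spin density and lower hindrance at the carbon para to oxygen should secure, one ortho site being blocked by bromine. It also needs cross- over homo-coupling, which the excess of 5, the slow addition of 4 and the HFIP medium (which disfavours O–C coupling) should secure, while the electron-poor chromonyl group and the limited charge protect product 8 from further oxidation.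

Step 4
Reactants: 8 3-(3-bromo-4-hydroxyphenyl)-7-(triisopropylsilyloxy)-4H-chromen-4-one
Product: 9 3-[3-bromo-4-(tert-butyldimethylsilyloxy)phenyl]-7-(triisopropylsilyloxy)-4H-chromen-4-one
Conditions: TBSCl (1.3 equiv), imidazole (2.5 equiv), DMF, rt
Reagents that add atoms: tert-butyldimethylsilyl chloride, CC(C)(C)[Si](C)(C)Cl
Why: Standard imidazole-mediated silylation of a phenol, which the ortho bromine does not prevent; masking the acidic 4'-hydroxyl avoids a phenoxide next to the C–Br bond in the cross-coupling.

Step 5
Reactants: 10 (R)-citronellal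
Product: 12 (R)-3,7-dimethyloct-6-en-1-yne, via alkenyl nonaflate 11 (not isolated)
Conditions: C4F9SO2F (1.15 equiv), P2-Et phosphazene base (2.3 equiv), DMF, −30 °C to rt
Reagents that add atoms: none
Why: Dehydrative alkyne synthesis from an enolisable aldehyde through its alkenyl nonaflate: the phosphazene base forms the enolate at C2, the sulfonyl fluoride traps it on oxygen, and a second equivalent of base eliminates nonaflate from 11 to give the terminal alkyne with all ten carbons; no bond to C3 is made or broken and C3 is never deprotonated, so the R configuration is carried over.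

Step 6
Reactants: 12 (R)-3,7-dimethyloct-6-en-1-yne (1.2 equiv)
Product: 13 2-[(1Z,3R)-3,7-dimethylocta-1,6-dien-1-yl]-4,4,5,5-tetramethyl-1,3,2-dioxaborolane
Conditions: HBpin (1.0 equiv), [Rh(cod)Cl]2 (1.5 mol %), P(i-Pr)3 (6 mol %), Et3N (1 equiv), cyclohexane, rt
Reagents that add atoms: pinacolborane, [H]B1OC(C)(C)C(C)(C)O1
Why: Rhodium-catalysed trans-hydroboration of a terminal alkyne: with the bulky electron-rich phosphine and Et3N the alkyne rearranges to a rhodium vinylidene by 1,2-shift of the acetylenic hydrogen, and boryl migration followed by reductive elimination places boron and C3 cis on the new alkene; the propargylic C–H is not involved, so the stereocentre is untouched, and the trisubstituted alkene is too hindered to react.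

Step 7
Reactants: 9 3-[3-bromo-4-(tert-butyldimethylsilyloxy)phenyl]-7-(triisopropylsilyloxy)-4H-chromen-4-one; 13 2-[(1Z,3R)-3,7-dimethylocta-1,6-dien-1-yl]-4,4,5,5-tetramethyl-1,3,2-dioxaborolane (1.3 equiv)
Product: 14 3-{4-(tert-butyldimethylsilyloxy)-3-[(1Z,3R)-3,7-dimethylocta-1,6-dien-1-yl]phenyl}-7-(triisopropylsilyloxy)-4H-chromen-4-one
Conditions: Pd(OAc)2 (5 mol %), SPhos (10 mol %), K3PO4 (3 equiv), THF/H2O 10:1, 50 °C
Reagents that add atoms: none
Why: Suzuki–Miyaura coupling of an aryl bromide with an alkenyl pinacol boronate proceeds with retention of alkene geometry, and the dialkylbiarylphosphine promotes oxidative addition into the electron-rich ortho-silyloxy C–Br bond under mild phosphate conditions that the chromone and both aryl silyl ethers should tolerate.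

Step 8
Reactants: 14 3-{4-(tert-butyldimethylsilyloxy)-3-[(1Z,3R)-3,7-dimethylocta-1,6-dien-1-yl]phenyl}-7-(triisopropylsilyloxy)-4H-chromen-4-one
Product: 15 7-hydroxy-3-{4-hydroxy-3-[(1Z,3R)-3,7-dimethylocta-1,6-dien-1-yl]phenyl}-4H-chromen-4-one
Conditions: Bu4NF (2.5 equiv), AcOH (2.5 equiv), THF, 0 °C to rt
Reagents that add atoms: none
Why: Fluoride-mediated cleavage of both aryl silyl ethers (Si–F bond formation), buffered with acetic acid so that ring C, the Z alkene and the allylic stereocentre are not exposed to strong base or acid.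

Compound list
1 | 2,4-dihydroxyacetophenone | CC(=O)c1ccc(O)cc1O | starting material
2 | 1-[2-hydroxy-4-(triisopropylsilyloxy)phenyl]ethan-1-one | CC(=O)c1ccc(O[Si](C(C)C)(C(C)C)C(C)C)cc1O | intermediate
3 | N,N-dimethylformamide dimethyl acetal | COC(OC)N(C)C | starting material
4 | (E)-3-(dimethylamino)-1-[2-hydroxy-4-(triisopropylsilyloxy)phenyl]prop-2-en-1-one | CN(C)/C=C/C(=O)c1ccc(O[Si](C(C)C)(C(C)C)C(C)C)cc1O | intermediate
5 | 2-bromophenol | Oc1ccccc1Br | starting material
6 | 2-(3-bromo-4-hydroxyphenyl)-3-(dimethylamino)-1-[2-hydroxy-4-(triisopropylsilyloxy)phenyl]prop-2-en-1-one (C-arylated enaminone, transient, alkene geometry not defined) | CN(C)C=C(c1ccc(O)c(Br)c1)C(=O)c1ccc(O[Si](C(C)C)(C(C)C)C(C)C)cc1O | intermediate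
7 | 3-(3-bromo-4-hydroxyphenyl)-2-(dimethylamino)-7-(triisopropylsilyloxy)chroman-4-one (transient aminal, configuration at C2 and C3 not defined) | CN(C)C1Oc2cc(O[Si](C(C)C)(C(C)C)C(C)C)ccc2C(=O)C1c1ccc(O)c(Br)c1 | intermediate
8 | 3-(3-bromo-4-hydroxyphenyl)-7-(triisopropylsilyloxy)-4H-chromen-4-one | O=c1c(-c2ccc(O)c(Br)c2)coc2cc(O[Si](C(C)C)(C(C)C)C(C)C)ccc12 | intermediate
9 | 3-[3-bromo-4-(tert-butyldimethylsilyloxy)phenyl]-7-(triisopropylsilyloxy)-4H-chromen-4-one | O=c1c(-c2ccc(O[Si](C)(C)C(C)(C)C)c(Br)c2)coc2cc(O[Si](C(C)C)(C(C)C)C(C)C)ccc12 | intermediate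
10 | (R)-citronellal, (3R)-3,7-dimethyloct-6-enal | CC(C)=CCC[C@@H](C)CC=O | starting material
11 | (3R)-3,7-dimethylocta-1,6-dien-1-yl nonafluorobutane-1-sulfonate (E/Z mixture at C1=C2, transient) | CC(C)=CCC[C@@H](C)C=COS(=O)(=O)C(F)(F)C(F)(F)C(F)(F)C(F)(F)F | intermediate
12 | (R)-3,7-dimethyloct-6-en-1-yne | CC(C)=CCC[C@@H](C)C#C | intermediate
13 | 2-[(1Z,3R)-3,7-dimethylocta-1,6-dien-1-yl]-4,4,5,5-tetramethyl-1,3,2-dioxaborolane | CC(C)=CCC[C@@H](C)/C=C\B1OC(C)(C)C(C)(C)O1 | intermediate
14 | 3-{4-(tert-butyldimethylsilyloxy)-3-[(1Z,3R)-3,7-dimethylocta-1,6-dien-1-yl]phenyl}-7-(triisopropylsilyloxy)-4H-chromen-4-one | CC(C)=CCC[C@@H](C)/C=C\c1cc(-c2coc3cc(O[Si](C(C)C)(C(C)C)C(C)C)ccc3c2=O)ccc1O[Si](C)(C)C(C)(C)C | intermediate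
15 | 7-hydroxy-3-{4-hydroxy-3-[(1Z,3R)-3,7-dimethylocta-1,6-dien-1-yl]phenyl}-4H-chromen-4-one | CC(C)=CCC[C@@H](C)/C=C\c1cc(-c2coc3cc(O)ccc3c2=O)ccc1O | target

Total step count: 8. Longest linear sequence: 6 steps (steps 1, 2, 3, 4, 7, 8); the side-chain branch (steps 5, 6) joins at step 7.

Steps most likely to fail

Step 3 (proposed new method). The enaminone may close under the protic conditions to the 3-unsubstituted chromone before the C–C bond forms, or it may homo-couple. Coupling may also occur at the ortho carbon or the oxygen of the phenol, and the product phenol may be oxidised further. Fallback by known chemistry, setting out from 4 and returning at 8: iodine-mediated cyclisation of 4 (I2, CHCl3, rt) should give 3-iodo-7-(triisopropylsilyloxy)-4H-chromen-4-one F1. Suzuki–Miyaura coupling of F1 with 4-hydroxyphenylboronic acid (Pd(PPh3)4, Na2CO3, DME/H2O, 70 °C) should give 3-(4-hydroxyphenyl)-7-(triisopropylsilyloxy)-4H-chromen-4-one F2. Monobromination ortho to the free 4'-hydroxyl (NBS 1.0 equiv, catalytic i-Pr2NH, CH2Cl2, 0 °C) should then deliver 8, ring A being deactivated by the carbonyl and carrying only a silyl ether.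

Step 5. Aldol self-condensation of the aldehyde under the strong base may compete, or the reaction may stall at the E-configured alkenyl nonaflate, whose syn elimination is slow. Fallback, setting out from 10 and returning at 12, by one-carbon degradation and re-homologation: proline-catalysed α-aminoxylation with nitrosobenzene (L-proline, CHCl3, 0 °C) should give (3R)-3,7-dimethyl-2-(phenylaminooxy)oct-6-enal F3. This is reduced in the same flask (NaBH4, EtOH) to (3R)-3,7-dimethyl-2-(phenylaminooxy)oct-6-en-1-ol F4. N–O cleavage (Zn, AcOH, rt) should give (3R)-3,7-dimethyloct-6-ene-1,2-diol F5, and glycol cleavage (NaIO4, THF/H2O) should give (R)-2,6-dimethylhept-5-enal F6. Ohira–Bestmann alkynylation (dimethyl (1-diazo-2-oxopropyl)phosphonate, K2CO3, MeOH, 0 °C, kept short and cold to avoid epimerisation of the α-stereocentre) should give 12. The configuration at C2 of F3 to F5 is immaterial, since that carbon is excised.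

Step 6. Z-selectivity may erode through competing syn-hydroboration of this α-branched alkyne, or the catalyst may be deactivated so that conversion is low. Fallback, setting out from 9 and 12 and returning at 14, without the boronate: Sonogashira coupling (Pd(PhCN)2Cl2, P(t-Bu)3, CuI, i-Pr2NH, dioxane, rt) should give 3-{4-(tert-butyldimethylsilyloxy)-3-[(3R)-3,7-dimethyloct-6-en-1-yn-1-yl]phenyl}-7-(triisopropylsilyloxy)-4H-chromen-4-one F7. Semihydrogenation over Pd/CaCO3 poisoned with Pb(OAc)2 (H2 1 atm, quinoline, EtOAc, rt) should then give 14 by syn delivery of hydrogen, the trisubstituted alkene and the chromone being left alone.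

Further compounds
F1 | step 3 | 3-iodo-7-(triisopropylsilyloxy)-4H-chromen-4-one | O=c1c(I)coc2cc(O[Si](C(C)C)(C(C)C)C(C)C)ccc12
F2 | step 3 | 3-(4-hydroxyphenyl)-7-(triisopropylsilyloxy)-4H-chromen-4-one | O=c1c(-c2ccc(O)cc2)coc2cc(O[Si](C(C)C)(C(C)C)C(C)C)ccc12
F3 | step 5 | (3R)-3,7-dimethyl-2-(phenylaminooxy)oct-6-enal (C2 not defined) | CC(C)=CCC[C@@H](C)C(C=O)ONc1ccccc1
F4 | step 5 | (3R)-3,7-dimethyl-2-(phenylaminooxy)oct-6-en-1-ol (C2 not defined) | CC(C)=CCC[C@@H](C)C(CO)ONc1ccccc1
F5 | step 5 | (3R)-3,7-dimethyloct-6-ene-1,2-diol (C2 not defined) | CC(C)=CCC[C@@H](C)C(O)CO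
F6 | step 5 | (R)-2,6-dimethylhept-5-enal | CC(C)=CCC[C@@H](C)C=O
F7 | step 6 | 3-{4-(tert-butyldimethylsilyloxy)-3-[(3R)-3,7-dimethyloct-6-en-1-yn-1-yl]phenyl}-7-(triisopropylsilyloxy)-4H-chromen-4-one | CC(C)=CCC[C@@H](C)C#Cc1cc(-c2coc3cc(O[Si](C(C)C)(C(C)C)C(C)C)ccc3c2=O)ccc1O[Si](C)(C)C(C)(C)C
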